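## Retrosynthetic overview

- The strategy rests on the ten-carbon side chain, numbered C1' (benzylic CH2) to C7' (CMe2) with a methyl on C3'. It is the skeleton of (E)-β-ocimene, and C1' and the C4' oxygen sit 1,4 and cis across the Z C2'=C3' alkene.
- Late disconnections: the C4' acetate (acetylation), the cinnamic Cα=Cβ bond (Doebner condensation with malonic acid), and the aryl–C1' bond (copper-catalysed SN2 coupling of an aryl Grignard reagent with a Z allylic bromide).
- The (2Z,4R)-ene-1,4-diol comes in one flask from (E)-β-ocimene by platinum-catalysed enantioselective 1,4-diboration (C1'–B and C4'–B) and oxidation, which sets the Z alkene and the C4' centre together.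
- No ring is formed; the benzene ring is bought as 3-bromo-4-methoxybenzaldehyde.

Key step: step 1

## Remarks (assumptions)

- The enantiomer of the TADDOL-derived phenylphosphonite is chosen to deliver boron to the C4' face that leads to the 4R diol. The ligand is a known compound, accessible in either form from the parent TADDOL and PhPCl2.
- Commercial β-ocimene is taken as the E-enriched grade. The Z isomer cannot place hydrogen inside the s-cis diene and should not give the 1,4-diol, so its products are removed when the diol is chromatographed.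

## Route

Step 1
Reactants: 1 (E)-β-ocimene; 2 bis(pinacolato)diboron
Product: 4 (2Z,4R)-3,7-dimethylocta-2,6-diene-1,4-diol, via bis(boronate) 3 (not isolated)
Conditions: Pt(dba)3 (3 mol%), the appropriate enantiomer of the TADDOL-derived phenylphosphonite (Ar = 3,5-di-tert-butylphenyl, 6 mol%), THF, 60 °C; then NaOH (3 M aq), H2O2 (30% aq), 0 °C → rt
Reagents that add atoms: hydrogen peroxide, OO
Why: Zerovalent platinum inserts into the B–B bond of 2, the diene of 1 binds in its s-cis form, the terminal C1'=C2' bond inserts into a Pt–B bond to give C1'–B and an allylplatinum boryl, and reductive elimination at C4' delivers the second boron from the same metal-bound face, so that C1' and C4' end cis on the new C2'=C3' bond. The closest known reaction is the platinum-catalysed enantioselective 1,4-diboration of trans-1,3-dienes with TADDOL-derived phosphonites followed by oxidation to (Z)-2-ene-1,4-diols, from which 1 differs only by its C3' methyl and its remote C6'=C7' alkene. No ring is closed. The C4' stereocentre is set under catalyst control, the chiral phosphonite on platinum choosing the face of C4' that receives boron, and the NaOH/H2O2 oxidation replaces both C–B bonds by C–O bonds with retention. The step needs 1,4- over 1,2-addition, the Z geometry and reaction at the diene only: the E C3'=C4' bond (hydrogen inside in the s-cis form) and the C3' methyl, which favours the s-cis conformer, secure the first two, and the isolated trisubstituted C6'=C7' alkene is neither a diene partner for platinum nor a substrate for alkaline peroxide.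

Step 2
Reactants: 4 (2Z,4R)-3,7-dimethylocta-2,6-diene-1,4-diol
Product: 5 (2Z,4R)-1,4-bis(tert-butyldimethylsilyloxy)-3,7-dimethylocta-2,6-diene
Conditions: TBSCl (2.5 equiv), imidazole (5 equiv), DMF, rt
Reagents that add atoms: tert-butyldimethylsilyl chloride, CC(C)(C)[Si](C)(C)Cl
Why: Silylation with TBSCl and imidazole (Corey silylation) is routine for primary and secondary allylic alcohols and masks the C4' oxygen so that it cannot close a 2,5-dihydrofuran once C1' is activated.

Step 3
Reactants: 5 (2Z,4R)-1,4-bis(tert-butyldimethylsilyloxy)-3,7-dimethylocta-2,6-diene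
Product: 6 (2Z,4R)-4-(tert-butyldimethylsilyloxy)-3,7-dimethylocta-2,6-dien-1-ol
Conditions: CSA (0.1 equiv), MeOH/CH2Cl2 (1:1), −10 °C
Reagents that add atoms: none
Why: Acid-catalysed methanolysis of silyl ethers is much faster at the unhindered primary position than at the secondary one flanked by the C3' methyl, so selective mono-desilylation should free only the C1' hydroxyl.

Step 4
Reactants: 6 (2Z,4R)-4-(tert-butyldimethylsilyloxy)-3,7-dimethylocta-2,6-dien-1-ol
Product: 7 (2Z,4R)-1-bromo-4-(tert-butyldimethylsilyloxy)-3,7-dimethylocta-2,6-diene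
Conditions: CBr4, PPh3, CH2Cl2, −20 → 0 °C; used at once
Reagents that add atoms: carbon tetrabromide, BrC(Br)(Br)Br
Why: The Appel reaction converts the primary allylic alcohol into the bromide by SN2 attack of bromide on the alkoxyphosphonium ion under neutral, cold conditions, which should leave the Z alkene, the silyl ether and C4' untouched.

Step 5
Reactants: 8 3-bromo-4-methoxybenzaldehyde
Product: 9 2-(3-bromo-4-methoxyphenyl)-1,3-dioxolane
Conditions: ethylene glycol (3 equiv), p-TsOH (2 mol%), toluene, reflux, Dean–Stark trap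
Reagents that add atoms: ethylene glycol, OCCO
Why: Acid-catalysed acetalisation with azeotropic removal of water protects the aldehyde as a 1,3-dioxolane that tolerates Grignard formation.

Step 6
Reactants: 9 2-(3-bromo-4-methoxyphenyl)-1,3-dioxolane; 7 (2Z,4R)-1-bromo-4-(tert-butyldimethylsilyloxy)-3,7-dimethylocta-2,6-diene
Product: 11 2-{3-[(2Z,4R)-4-(tert-butyldimethylsilyloxy)-3,7-dimethylocta-2,6-dien-1-yl]-4-methoxyphenyl}-1,3-dioxolane, via aryl Grignard reagent 10 (not isolated)
Conditions: Mg (I2 crystal), THF, 45 °C; then 7, CuI (10 mol%), THF, −30 → 0 °C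
Reagents that add atoms: none
Why: Magnesium insertion gives the aryl Grignard reagent, and the copper-catalysed allylic substitution should take place at the unsubstituted C1' in the SN2 sense, because the γ-carbon C3' is fully substituted and shielded by the silyloxy carbinol, with the Z geometry kept and C4' not involved.

Step 7
Reactants: 11 2-{3-[(2Z,4R)-4-(tert-butyldimethylsilyloxy)-3,7-dimethylocta-2,6-dien-1-yl]-4-methoxyphenyl}-1,3-dioxolane
Product: 12 3-[(2Z,4R)-4-hydroxy-3,7-dimethylocta-2,6-dien-1-yl]-4-methoxybenzaldehyde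
Conditions: HCl (2 M aq), THF, rt
Reagents that add atoms: water, O
Why: Aqueous acid hydrolyses the electron-rich aryl dioxolane quickly (acetal hydrolysis) and cleaves the secondary silyl ether at the Si–O bond, so the C4'–O bond is never broken and the configuration should be kept.

Step 8
Reactants: 12 3-[(2Z,4R)-4-hydroxy-3,7-dimethylocta-2,6-dien-1-yl]-4-methoxybenzaldehyde; 13 malonic acid
Product: 15 (2E)-3-{3-[(2Z,4R)-4-hydroxy-3,7-dimethylocta-2,6-dien-1-yl]-4-methoxyphenyl}prop-2-enoic acid, via arylidenemalonic acid 14 (not isolated)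
Conditions: pyridine, piperidine (0.1 equiv), 90 °C; then cold aqueous citric acid to pH 3–4
Reagents that add atoms: none
Why: In the Knoevenagel–Doebner condensation the aldehyde condenses with malonic acid under piperidine catalysis and the adduct loses CO2 in hot pyridine, which should give the thermodynamically favoured (E)-cinnamic acid without touching the free alcohol.

Step 9
Reactants: 15 (2E)-3-{3-[(2Z,4R)-4-hydroxy-3,7-dimethylocta-2,6-dien-1-yl]-4-methoxyphenyl}prop-2-enoic acid
Product: 17 (2E)-3-{3-[(2Z,4R)-4-acetoxy-3,7-dimethylocta-2,6-dien-1-yl]-4-methoxyphenyl}prop-2-enoic acid (CNP0206859.2), via mixed carboxylic acetic anhydride 16 (not isolated)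
Conditions: Ac2O (3 equiv), pyridine, DMAP (5 mol%), CH2Cl2, 0 °C → rt; then H2O, THF, NaHCO3, rt; citric acid to pH 3–4
Reagents that add atoms: acetic anhydride, CC(=O)OC(C)=O
Why: DMAP-catalysed acylation of the secondary alcohol with acetic anhydride takes place at oxygen with retention at C4', and the mixed anhydride formed at the carboxyl group should be hydrolysed back to the acid in the aqueous stage.

## Compound list

1 | (E)-β-ocimene, (3E)-3,7-dimethylocta-1,3,6-triene | C=C/C(C)=C/CC=C(C)C | starting material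
2 | bis(pinacolato)diboron | CC1(C)OB(OC1(C)C)B1OC(C)(C)C(C)(C)O1 | starting material
3 | 2,2'-[(2Z,4R)-3,7-dimethylocta-2,6-diene-1,4-diyl]bis(4,4,5,5-tetramethyl-1,3,2-dioxaborolane) | CC1(C)OB(C/C=C(/C)[C@@H](CC=C(C)C)B2OC(C)(C)C(C)(C)O2)OC1(C)C | intermediate (not isolated)
4 | (2Z,4R)-3,7-dimethylocta-2,6-diene-1,4-diol | OC/C=C(/C)[C@@H](CC=C(C)C)O | intermediate
5 | (2Z,4R)-1,4-bis(tert-butyldimethylsilyloxy)-3,7-dimethylocta-2,6-diene | CC(C)(C)[Si](C)(C)OC/C=C(/C)[C@@H](CC=C(C)C)O[Si](C)(C)C(C)(C)C | intermediate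
6 | (2Z,4R)-4-(tert-butyldimethylsilyloxy)-3,7-dimethylocta-2,6-dien-1-ol | OC/C=C(/C)[C@@H](CC=C(C)C)O[Si](C)(C)C(C)(C)C | intermediate
7 | (2Z,4R)-1-bromo-4-(tert-butyldimethylsilyloxy)-3,7-dimethylocta-2,6-diene | BrC/C=C(/C)[C@@H](CC=C(C)C)O[Si](C)(C)C(C)(C)C | intermediate
8 | 3-bromo-4-methoxybenzaldehyde | COc1ccc(C=O)cc1Br | starting material
9 | 2-(3-bromo-4-methoxyphenyl)-1,3-dioxolane | COc1ccc(C2OCCO2)cc1Br | intermediate
10 | [5-(1,3-dioxolan-2-yl)-2-methoxyphenyl]magnesium bromide | COc1ccc(C2OCCO2)cc1[Mg]Br | intermediate (not isolated)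
11 | 2-{3-[(2Z,4R)-4-(tert-butyldimethylsilyloxy)-3,7-dimethylocta-2,6-dien-1-yl]-4-methoxyphenyl}-1,3-dioxolane | COc1ccc(C2OCCO2)cc1C/C=C(/C)[C@@H](CC=C(C)C)O[Si](C)(C)C(C)(C)C | intermediate
12 | 3-[(2Z,4R)-4-hydroxy-3,7-dimethylocta-2,6-dien-1-yl]-4-methoxybenzaldehyde | COc1ccc(C=O)cc1C/C=C(/C)[C@@H](CC=C(C)C)O | intermediate
13 | malonic acid | OC(=O)CC(=O)O | starting material
14 | 2-({3-[(2Z,4R)-4-hydroxy-3,7-dimethylocta-2,6-dien-1-yl]-4-methoxyphenyl}methylidene)propanedioic acid | COc1ccc(C=C(C(=O)O)C(=O)O)cc1C/C=C(/C)[C@@H](CC=C(C)C)O | intermediate (not isolated)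
15 | (2E)-3-{3-[(2Z,4R)-4-hydroxy-3,7-dimethylocta-2,6-dien-1-yl]-4-methoxyphenyl}prop-2-enoic acid | COc1ccc(/C=C/C(=O)O)cc1C/C=C(/C)[C@@H](CC=C(C)C)O | intermediate
16 | acetic (2E)-3-{3-[(2Z,4R)-4-acetoxy-3,7-dimethylocta-2,6-dien-1-yl]-4-methoxyphenyl}prop-2-enoic anhydride | COc1ccc(/C=C/C(=O)OC(C)=O)cc1C/C=C(/C)[C@@H](CC=C(C)C)OC(C)=O | intermediate (not isolated)
17 | (2E)-3-{3-[(2Z,4R)-4-acetoxy-3,7-dimethylocta-2,6-dien-1-yl]-4-methoxyphenyl}prop-2-enoic acid (CNP0206859.2) | COc1ccc(/C=C/C(=O)O)cc1C/C=C(/C)[C@@H](CC=C(C)C)OC(C)=O | target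

## Step count

Total steps: 9. Longest linear sequence: 8 (steps 1, 2, 3, 4, 6, 7, 8, 9); step 5 is the one-step side branch.

## Steps most likely to fail

**Step 1.** The C3' methyl may change how the diene sits in the chiral pocket, giving poor enantioface selection at C4', and 1,2-addition across the terminal alkene may compete.

Fallback: it sets out from acetal 9 and comes back at 11, replacing steps 1 to 4 and 6. The C4' centre is bought, and the Z alkene is made by the Wittig reaction of an α-silyloxy methyl ketone with an unstabilised ylide, which is known to place the oxygen-bearing carbon cis to the ylide carbon.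
- Grignard reagent 10 (from 9 as in step 6) is added to ethylene oxide (CuI cat., THF, −20 °C) to give 2-[5-(1,3-dioxolan-2-yl)-2-methoxyphenyl]ethanol F1.
- I2, PPh3 and imidazole convert it into 2-[3-(2-iodoethyl)-4-methoxyphenyl]-1,3-dioxolane F2.
- PPh3 in MeCN at reflux gives {2-[5-(1,3-dioxolan-2-yl)-2-methoxyphenyl]ethyl}triphenylphosphonium iodide F3.
- Separately, bought methyl (R)-glycidate F4 is opened at its CH2 by 2-methylprop-1-enylmagnesium bromide (CuBr·SMe2 cat., THF, −40 °C) to methyl (R)-2-hydroxy-5-methylhex-4-enoate F5.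
- Silylation (TBSCl, imidazole) gives methyl (R)-2-(tert-butyldimethylsilyloxy)-5-methylhex-4-enoate F6.
- MeNHOMe·HCl and iPrMgCl give (R)-2-(tert-butyldimethylsilyloxy)-N-methoxy-N,5-dimethylhex-4-enamide F7.
- MeMgBr gives (R)-3-(tert-butyldimethylsilyloxy)-6-methylhept-5-en-2-one F8.
- Deprotonation of F3 with KN(SiMe3)2 (THF, −78 °C) gives the ylide {2-[5-(1,3-dioxolan-2-yl)-2-methoxyphenyl]ethylidene}triphenylphosphorane F9, which with F8 at −78 °C should give 11.

**Step 6.** The aryl group may attack C3' (SN2'), the Z geometry may be lost through equilibration of the allylcopper intermediate, or the labile bromide 7 may decompose before it couples, by cyclisation onto the silyloxy oxygen or by allylic shift of bromide.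

Fallback: it sets out from alcohol 6 and comes back at 12, avoiding the bromide, the Grignard reagent and the acetal.
- 6 is acylated (ClCO2Me, pyridine, CH2Cl2, 0 °C) to methyl (2Z,4R)-4-(tert-butyldimethylsilyloxy)-3,7-dimethylocta-2,6-dien-1-yl carbonate F10.
- F10 is coupled with bought 5-formyl-2-methoxyphenylboronic acid F11 under Pd(PPh3)4 (zerovalent palladium, 5 mol%) in THF at 60 °C without added base, in an allyl–aryl Suzuki–Miyaura coupling. The aryl group should join the unsubstituted C1' terminus of the π-allyl complex, and syn/anti exchange at the fully substituted C3' terminus is slow, so the Z geometry should survive.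
- The product, 3-[(2Z,4R)-4-(tert-butyldimethylsilyloxy)-3,7-dimethylocta-2,6-dien-1-yl]-4-methoxybenzaldehyde F12, is desilylated with HCl (2 M aq) in THF to 12.

**Step 7.** The acid needed to cleave the hindered secondary silyl ether may ionise the allylic C4' alcohol, with 1,3-transposition or loss of configuration, or the silyl ether may be cleaved incompletely.

Fallback: it sets out from 11 and comes back at target 17; the free allylic alcohol never meets acid.
- Bu4NF (THF, rt) removes the silyl group to give (2Z,4R)-1-[5-(1,3-dioxolan-2-yl)-2-methoxyphenyl]-3,7-dimethylocta-2,6-dien-4-ol F13.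
- Ac2O, pyridine and DMAP give (2Z,4R)-1-[5-(1,3-dioxolan-2-yl)-2-methoxyphenyl]-3,7-dimethylocta-2,6-dien-4-yl acetate F14.
- PPTS in wet acetone at rt unmasks (2Z,4R)-1-(5-formyl-2-methoxyphenyl)-3,7-dimethylocta-2,6-dien-4-yl acetate F15.
- Doebner condensation with malonic acid 13 (pyridine, piperidine cat., 80 °C) passes through 2-({3-[(2Z,4R)-4-acetoxy-3,7-dimethylocta-2,6-dien-1-yl]-4-methoxyphenyl}methylidene)propanedioic acid F16 to 17.

## Further compounds

F1 | step 1 | 2-[5-(1,3-dioxolan-2-yl)-2-methoxyphenyl]ethanol | COc1ccc(C2OCCO2)cc1CCO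
F2 | step 1 | 2-[3-(2-iodoethyl)-4-methoxyphenyl]-1,3-dioxolane | COc1ccc(C2OCCO2)cc1CCI
F3 | step 1 | {2-[5-(1,3-dioxolan-2-yl)-2-methoxyphenyl]ethyl}triphenylphosphonium iodide | COc1ccc(C2OCCO2)cc1CC[P+](c1ccccc1)(c1ccccc1)c1ccccc1.[I-]
F4 | step 1 | methyl (R)-glycidate, methyl (2R)-oxirane-2-carboxylate (bought) | COC(=O)[C@H]1CO1
F5 | step 1 | methyl (R)-2-hydroxy-5-methylhex-4-enoate | COC(=O)[C@H](O)CC=C(C)C
F6 | step 1 | methyl (R)-2-(tert-butyldimethylsilyloxy)-5-methylhex-4-enoate | COC(=O)[C@H](O[Si](C)(C)C(C)(C)C)CC=C(C)C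
F7 | step 1 | (R)-2-(tert-butyldimethylsilyloxy)-N-methoxy-N,5-dimethylhex-4-enamide | CON(C)C(=O)[C@H](O[Si](C)(C)C(C)(C)C)CC=C(C)C
F8 | step 1 | (R)-3-(tert-butyldimethylsilyloxy)-6-methylhept-5-en-2-one | CC(=O)[C@H](O[Si](C)(C)C(C)(C)C)CC=C(C)C
F9 | step 1 | {2-[5-(1,3-dioxolan-2-yl)-2-methoxyphenyl]ethylidene}triphenylphosphorane | COc1ccc(C2OCCO2)cc1CC=P(c1ccccc1)(c1ccccc1)c1ccccc1
F10 | step 6 | methyl (2Z,4R)-4-(tert-butyldimethylsilyloxy)-3,7-dimethylocta-2,6-dien-1-yl carbonate | COC(=O)OC/C=C(/C)[C@@H](CC=C(C)C)O[Si](C)(C)C(C)(C)C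
F11 | step 6 | 5-formyl-2-methoxyphenylboronic acid (bought) | COc1ccc(C=O)cc1B(O)O
F12 | step 6 | 3-[(2Z,4R)-4-(tert-butyldimethylsilyloxy)-3,7-dimethylocta-2,6-dien-1-yl]-4-methoxybenzaldehyde | COc1ccc(C=O)cc1C/C=C(/C)[C@@H](CC=C(C)C)O[Si](C)(C)C(C)(C)C
F13 | step 7 | (2Z,4R)-1-[5-(1,3-dioxolan-2-yl)-2-methoxyphenyl]-3,7-dimethylocta-2,6-dien-4-ol | COc1ccc(C2OCCO2)cc1C/C=C(/C)[C@@H](CC=C(C)C)O
F14 | step 7 | (2Z,4R)-1-[5-(1,3-dioxolan-2-yl)-2-methoxyphenyl]-3,7-dimethylocta-2,6-dien-4-yl acetate | COc1ccc(C2OCCO2)cc1C/C=C(/C)[C@@H](CC=C(C)C)OC(C)=O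
F15 | step 7 | (2Z,4R)-1-(5-formyl-2-methoxyphenyl)-3,7-dimethylocta-2,6-dien-4-yl acetate | COc1ccc(C=O)cc1C/C=C(/C)[C@@H](CC=C(C)C)OC(C)=O
F16 | step 7 | 2-({3-[(2Z,4R)-4-acetoxy-3,7-dimethylocta-2,6-dien-1-yl]-4-methoxyphenyl}methylidene)propanedioic acid | COc1ccc(C=C(C(=O)O)C(=O)O)cc1C/C=C(/C)[C@@H](CC=C(C)C)OC(C)=O
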